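Start from a one-step world: substrate plus gas gives target and released group, the gas is held, so treat its concentration as a constant and let a single rate constant each way draw the curve. This is the bench rule of constant gas, pseudo-first-order in substrate.

| setting | oak | elm | flask |
|---|---|---|---|
| substrate | 0.40 M | 0.27 M | 0.40 M |
| gas | 60 mM (held) | 60 mM (held) | 60 mM (held) |
| temperature | 80 °C | 65 °C | 80 °C |
| remark | the very flask that is asked about, followed so far | run made earlier |  |
| time |  |  | 10 h |

| run | time / h | target / % |
|---|---|---|
| oak | 1.50 | 14.9 |
| oak | 3.00 | 20.6 |
| oak | 5.00 | 23.4 |
| oak | 6.00 | 23.7 |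
| elm | 0.200 | 0.3 |
| elm | 0.500 | 3.7 |
| elm | 1.33 | 14.5 |
| elm | 3.00 | 26.7 |

(readings scatter by 1 percentage point)

- additions bring no volume worth counting
- at the start none of the gas is in solution

- red: change nothing and wait 20 h more
- blue: at 10 h add substrate, 50.0% of the amount charged, then wait 20 h
- teal: at 10 h raise the temperature by 15 K, then wait 20 h
- grey: at 10 h take out 90% of the released group then present, then wait 20 h

* target, in percent of the substrate first charged, at 10 h
* which option adds most target ("none" when 2 percentage points or less is all one gets) (red / blue / teal / grey / none)
* target present, in percent of the substrate first charged, after teal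
* target present, in percent of the substrate first charged, after grey

Apply the rule honestly. The last two oak readings differ by 0.3 percentage points, less than the scatter of 1 point, so it calls oak finished, and my own figure for target at 10 h stays near 23.7%.

Now write the balance of the gas, the smaller amount in the charge. The liquid starts empty and holds at most 60 mM of dissolved gas, and each substrate turned costs one gas; so gas crossed is at least the gas spent, and whatever else holds gas adds to that. Divide by the substrate charged. Let φ = csat/cA, here 15.0%, be the filling share: the part of the oak substrate that one full liquid can turn. Let N, the number of fillings, be the share turned divided by φ.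

The rule is safe while N is small against one. Oak's first reading, 14.9% at 1.50 h, already matches φ, and its last gives N of at least 1.58. Elm, with φ of 22.2%, gives at least 1.20. "At least" matters: nobody read the substrate, so target is merely a floor on what turned. Past this border the gas is a flow, not a stock. In oak a flat target is a statement about target; substrate went unread.

The forecast says “The simplest reading is a reversible reaction” and gives 24%, picks grey, and puts 20.5% after teal and 35% after grey.

The flask gives 20.8% at 10 h; teal is best, with 37.4%, while grey gives 17.2%.

    target ⇌ isomer of the product (K = 4.80, k = 1.70 × 10⁻⁴ s⁻¹, Ea = 104 kJ mol⁻¹, ΔH = −76.0 kJ mol⁻¹)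
    reagent ⇌ dormant form (K = 8.80, k = 6.40 × 10⁻⁴ s⁻¹, Ea = 104 kJ mol⁻¹, ΔH = −20.0 kJ mol⁻¹)
    gas ⇌ reagent, rate k3*(csat - [reagent]) (kL = 6.90 × 10⁻⁴ s⁻¹)
    substrate + reagent → target + released group (k = 0.00240 M⁻¹ s⁻¹, Ea = 56.0 kJ mol⁻¹)
    (constants at 80 °C)

Substrate left at 10.0 h is 6.81%, so 93.2% has turned, which by φ is 6.21 fillings, while target accounts for 1.39 and the isomer of the product holds 72.4%. The same flask stopped at 2.5 h still has 65% of its substrate, so it has spent 2.33 fillings, with target at 19.3% and the isomer of the product at 15.5%.

The numbers in the tables are simulated for substances that don't exist; the scatter is artificial.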